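**Assumption:** natural (3R,3'R,6'R)-lutein (marigold extract, sold in bulk) is taken as the commercial starting material. Read against lutein, the target SMILES has the opposite configuration at C3 of ring A (3-OH trans to 6-OH), so one inversion at C3 is planned. Ring A is the C1–C6 ring and ring B is the C1'–C6' ring.

## Retrosynthetic overview

1. Target 17 ⇐ 15 by ester and silyl removal; 15 ⇐ 14 by re-forming the C3–O bond with inversion (Mitsunobu).
2. 14 ⇐ 11 by epoxide to exocyclic allylic alcohol isomerisation; 11 ⇐ 10 by hydroxyl-directed epoxidation of C5=C6 (forms C6–O, sets C6).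
3. 10 ⇐ 8 by base-induced opening of the 5,8-epoxide (new step); 8 ⇐ 6 by epoxidation and 5,6 to 5,8 oxygen shift (the C8–O bond, the key C–O construction).
4. 6 ⇐ lutein 1 by MnO2 oxidation of the allylic carbinol, bulky-hydride return and silylation, which tells the two secondary hydroxyls apart.
5. Rings: both carbocycles and the all-E polyene come intact from lutein; only transient oxiranes and one 2,5-dihydrofuran are made and opened again, and no C–C bond is formed.

## Route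

**Step 1**
Reactants: 1 (3R,3'R,6'R)-lutein
Product: 2 3'-oxolutein
Conditions: MnO2 (activated, 20 equiv), CH2Cl2, rt, dark
Reagents that add atoms: none
Why: Allylic alcohol oxidation with MnO2: only the 3'-carbinol of ring B is allylic, so it alone is dehydrogenated to the enone, which tells the two secondary hydroxyls apart (the 3' centre is removed here and set again in step 2; C3 and C6' are untouched).

**Step 2**
Reactants: 2 3'-oxolutein
Product: 6 3'-O-TBS-lutein, via TMS ether 3 (not isolated), via potassium alkoxide 4 (not isolated), via bis-silyl ether 5 (not isolated)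
Conditions: TMSCl, Et3N, THF, 0 °C; K[sBu3BH] (K-Selectride), −78 °C; TBSOTf, −78 to 0 °C; then K2CO3 (cat.), MeOH, 0 °C
Reagents that add atoms: TBSOTf, CC(C)(C)[Si](C)(C)OS(=O)(=O)C(F)(F)F
Why: Transient O-silylation of the only hydroxyl, then diastereoselective 1,2-reduction of the β,β-disubstituted enone by the bulky borohydride from the face opposite the axial C1' methyl (the C6' chain is pseudo-axial because of allylic strain with the C5' methyl), which should return the trans (3'R) carbinol as I recall for 3-oxo-α-ionone-type rings, its potassium alkoxide being trapped as the TBS ether before the labile TMS ether is methanolysed; any (3'S) epimer is removed by chromatography.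

**Step 3**
Reactants: 6 3'-O-TBS-lutein
Product: 8 furanoid 5,8-epoxide of 6 (C5/C8 isomer mixture), via 5,6-epoxide 7 (not isolated)
Conditions: mCPBA (1.05 equiv), CH2Cl2, −20 °C; then CSA (5 mol %), 0 °C
Reagents that add atoms: mCPBA, OOC(=O)c1cccc(Cl)c1
Why: Prilezhaev epoxidation at the most electron-rich, tetrasubstituted C5=C6 bond, then the acid-catalysed furanoid rearrangement of carotenoid 5,6-epoxides, in which the oxirane oxygen attacks C8 of the polyenyl cation (allylic SN1-type C–O bond formation); the C5, C6 and C8 configurations do not matter because all three centres become planar in step 4.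

**Step 4**
Reactants: 8 furanoid 5,8-epoxide
Product: 10 8-oxo-7,8-dihydro ketone, via dilithium dienolate 9 (not isolated)
Conditions: LiN(iPr)2 (3.2 equiv), THF, −78 to −40 °C; AcOH, −78 °C
Reagents that add atoms: none
Why: Proposed new method: base-induced ring-opening of a carotenoid furanoid oxide — LiN(iPr)2, pre-coordinated to the ring oxygen, removes the doubly allylic C8–H, the resulting 2,5-dihydrofuran-2-yl anion opens by six-electron (electrocyclic, formally vinylogous E1cB) cleavage of the C5–O bond to the lithium dienolate 9, so the ether oxygen becomes the C8 carbonyl oxygen and C5=C6 is restored, and kinetic protonation at the α-carbon C7 gives the deconjugated β,γ-enone; the closest known reactions are the strong-base opening of 2,5-dihydrofuran to the (Z)-dienolate of crotonaldehyde and the deconjugative protonation of dienolates, neither shown on a carotenoid furanoid.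

**Step 5**
Reactants: 10 8-oxo-7,8-dihydro ketone
Product: 11 syn-5,6-epoxy ketone (3S,5S,6R)
Conditions: VO(acac)2 (5 mol %), tBuOOH (1.5 equiv), CH2Cl2, 0 °C to rt
Reagents that add atoms: tert-butyl hydroperoxide, CC(C)(C)OO
Why: Hydroxyl-directed epoxidation (VO(acac)2/tBuOOH, Sharpless–Michaelson type): the homoallylic 3-alkoxide bound to the vanadium peroxo complex delivers oxygen to its own face of the tetrasubstituted C5=C6 bond, so C5 (S) and C6 (R) are set by the lutein-derived C3 centre, while the polyene and ring B, which lack a directing hydroxyl, do not react.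

**Step 6**
Reactants: 11 syn-5,6-epoxy ketone
Product: 14 (3S,6R)-3,6-dihydroxy-5(18)-en-8-one (3-epimer of silylated target), via bis-TMS enol ether 12 (not isolated), via lithium alkoxide 13 (not isolated)
Conditions: LiN(iPr)2/TMSCl (internal quench, 2.3 equiv each), THF, −78 °C; LiNEt2 (4 equiv), −78 to 0 °C; AcOH/THF/H2O, 0 °C
Reagents that add atoms: none
Why: Internal-quench enol silylation masks the C8 ketone before its enolate can open the oxirane by β-elimination, after which the lithium amide-promoted epoxide to allylic alcohol isomerisation (syn β-elimination, Crandall–Rickborn type) removes a proton from the C18 methyl and breaks C5–O, so the C6–O bond and its (R) configuration are kept and the exocyclic C5=C18 bond is formed; dilute AcOH then hydrolyses the TMS ether and enol ether.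

**Step 7**
Reactants: 14 (3S,6R)-3,6-dihydroxy-5(18)-en-8-one
Product: 15 (3R)-3-chloroacetate
Conditions: ClCH2CO2H, PPh3, DIAD, toluene, 0 °C to rt
Reagents that add atoms: chloroacetic acid, OC(=O)CCl
Why: Mitsunobu reaction: chloroacetate displaces the oxyphosphonium group at C3 by SN2 with inversion to (3R), now trans to the 6-hydroxyl; the tertiary 6-hydroxyl does not react and the allylic 3'-hydroxyl is protected.

**Step 8**
Reactants: 15 (3R)-3-chloroacetate
Product: 17 target, via 3'-O-TBS triol 16 (not isolated)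
Conditions: K2CO3 (cat.), MeOH/THF, −10 °C; then HF·pyridine, pyridine, THF, 0 °C to rt
Reagents that add atoms: none
Why: Carbonate-catalysed methanolysis of the activated chloroacetate is fast at −10 °C (no retro-aldol cleavage of the β-hydroxy ketone), and buffered HF·pyridine then removes the TBS ether without ionising the allylic or tertiary alcohols; no stereocentre is involved.

## Compound list

1 | (3R,3'R,6'R)-lutein, β,ε-carotene-3,3'-diol | CC1=C(C(C)(C)C[C@H](O)C1)/C=C/C(C)=C/C=C/C(C)=C/C=C/C=C(C)/C=C/C=C(C)/C=C/[C@H]1C(C)=C[C@H](O)CC1(C)C | starting material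

2 | 3'-oxolutein, (3R,6'R)-3-hydroxy-β,ε-caroten-3'-one | CC1=C(C(C)(C)C[C@H](O)C1)/C=C/C(C)=C/C=C/C(C)=C/C=C/C=C(C)/C=C/C=C(C)/C=C/[C@H]1C(C)=CC(=O)CC1(C)C | intermediate

3 | 3-O-TMS ether of 2 | CC1=C(C(C)(C)C[C@H](O[Si](C)(C)C)C1)/C=C/C(C)=C/C=C/C(C)=C/C=C/C=C(C)/C=C/C=C(C)/C=C/[C@H]1C(C)=CC(=O)CC1(C)C | intermediate (not isolated)

4 | potassium (3'R)-alkoxide of 3-O-TMS-lutein | CC1=C(C(C)(C)C[C@H](O[Si](C)(C)C)C1)/C=C/C(C)=C/C=C/C(C)=C/C=C/C=C(C)/C=C/C=C(C)/C=C/[C@H]1C(C)=C[C@H]([O-])CC1(C)C.[K+] | intermediate (not isolated)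

5 | 3-O-TMS-3'-O-TBS-lutein | CC1=C(C(C)(C)C[C@H](O[Si](C)(C)C)C1)/C=C/C(C)=C/C=C/C(C)=C/C=C/C=C(C)/C=C/C=C(C)/C=C/[C@H]1C(C)=C[C@H](O[Si](C)(C)C(C)(C)C)CC1(C)C | intermediate (not isolated)

6 | 3'-O-TBS-lutein, (3R,3'R,6'R)-3'-(tert-butyldimethylsilyloxy)-β,ε-caroten-3-ol | CC1=C(C(C)(C)C[C@H](O)C1)/C=C/C(C)=C/C=C/C(C)=C/C=C/C=C(C)/C=C/C=C(C)/C=C/[C@H]1C(C)=C[C@H](O[Si](C)(C)C(C)(C)C)CC1(C)C | intermediate

7 | (3S,3'R,6'R)-5,6-epoxy-5,6-dihydro derivative of 6, both oxirane faces (C5, C6 left open) | CC12C[C@@H](O)CC(C)(C)C1(O2)/C=C/C(C)=C/C=C/C(C)=C/C=C/C=C(C)/C=C/C=C(C)/C=C/[C@H]1C(C)=C[C@H](O[Si](C)(C)C(C)(C)C)CC1(C)C | intermediate (not isolated)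

8 | (3S,3'R,6'R)-5,8-epoxy-5,8-dihydro (furanoid) derivative of 6, mixture at C5 and C8 (left open) | CC12C[C@@H](O)CC(C)(C)C1=CC(O2)/C(C)=C/C=C/C(C)=C/C=C/C=C(C)/C=C/C=C(C)/C=C/[C@H]1C(C)=C[C@H](O[Si](C)(C)C(C)(C)C)CC1(C)C | intermediate

9 | dilithium 3-alkoxide C8-dienolate (O and C6 cis on C7=C8) | CC1=C(C(C)(C)C[C@H]([O-])C1)/C=C(\[O-])/C(C)=C/C=C/C(C)=C/C=C/C=C(C)/C=C/C=C(C)/C=C/[C@H]1C(C)=C[C@H](O[Si](C)(C)C(C)(C)C)CC1(C)C.[Li+].[Li+] | intermediate (not isolated)

10 | (3R,3'R,6'R)-3-hydroxy-3'-(tert-butyldimethylsilyloxy)-7,8-dihydro-β,ε-caroten-8-one | CC1=C(C(C)(C)C[C@H](O)C1)CC(=O)/C(C)=C/C=C/C(C)=C/C=C/C=C(C)/C=C/C=C(C)/C=C/[C@H]1C(C)=C[C@H](O[Si](C)(C)C(C)(C)C)CC1(C)C | intermediate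

11 | (3S,5S,6R,3'R,6'R)-5,6-epoxy-3-hydroxy-3'-(tert-butyldimethylsilyloxy)-5,6,7,8-tetrahydro-β,ε-caroten-8-one (oxirane cis to 3-OH) | C[C@]12C[C@@H](O)CC(C)(C)[C@]1(O2)CC(=O)/C(C)=C/C=C/C(C)=C/C=C/C=C(C)/C=C/C=C(C)/C=C/[C@H]1C(C)=C[C@H](O[Si](C)(C)C(C)(C)C)CC1(C)C | intermediate

12 | 3-O-TMS ether, C8 TMS enol ether of 11 (C7=C8 geometry left open) | C[C@]12C[C@@H](O[Si](C)(C)C)CC(C)(C)[C@]1(O2)C=C(O[Si](C)(C)C)/C(C)=C/C=C/C(C)=C/C=C/C=C(C)/C=C/C=C(C)/C=C/[C@H]1C(C)=C[C@H](O[Si](C)(C)C(C)(C)C)CC1(C)C | intermediate (not isolated)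

13 | lithium 6-alkoxide of the 5(18)-ene, still carrying both TMS groups | C=C1C[C@@H](O[Si](C)(C)C)CC(C)(C)[C@]1([O-])C=C(O[Si](C)(C)C)/C(C)=C/C=C/C(C)=C/C=C/C=C(C)/C=C/C=C(C)/C=C/[C@H]1C(C)=C[C@H](O[Si](C)(C)C(C)(C)C)CC1(C)C.[Li+] | intermediate (not isolated)

14 | (3S,6R,3'R,6'R)-3,6-dihydroxy-3'-(tert-butyldimethylsilyloxy)-7,8-dihydro-γ,ε-caroten-8-one (3-OH cis to 6-OH) | C=C1C[C@@H](O)CC(C)(C)[C@]1(O)CC(=O)/C(C)=C/C=C/C(C)=C/C=C/C=C(C)/C=C/C=C(C)/C=C/[C@H]1C(C)=C[C@H](O[Si](C)(C)C(C)(C)C)CC1(C)C | intermediate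

15 | (3R,6R,3'R,6'R)-3-(chloroacetoxy)-6-hydroxy-3'-(tert-butyldimethylsilyloxy)-7,8-dihydro-γ,ε-caroten-8-one | C=C1C[C@H](OC(=O)CCl)CC(C)(C)[C@]1(O)CC(=O)/C(C)=C/C=C/C(C)=C/C=C/C=C(C)/C=C/C=C(C)/C=C/[C@H]1C(C)=C[C@H](O[Si](C)(C)C(C)(C)C)CC1(C)C | intermediate

16 | (3R,6R,3'R,6'R)-3,6-dihydroxy-3'-(tert-butyldimethylsilyloxy)-7,8-dihydro-γ,ε-caroten-8-one | C=C1C[C@H](O)CC(C)(C)[C@]1(O)CC(=O)/C(C)=C/C=C/C(C)=C/C=C/C=C(C)/C=C/C=C(C)/C=C/[C@H]1C(C)=C[C@H](O[Si](C)(C)C(C)(C)C)CC1(C)C | intermediate (not isolated)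

17 | (3R,6R,3'R,6'R)-3,6,3'-trihydroxy-7,8-dihydro-γ,ε-caroten-8-one | C=C1C[C@H](O)CC(C)(C)[C@]1(O)CC(=O)/C(C)=C/C=C/C(C)=C/C=C/C=C(C)/C=C/C=C(C)/C=C/[C@H]1C(C)=C[C@H](O)CC1(C)C | target

## Step count and weak points

Total steps: 8. Longest linear sequence: 8 (the route is fully linear from 1).

**Step 4 (the proposed new step).** LiN(iPr)2 may instead deprotonate at C6' or at a polyene methyl, or the dienolate may protonate at C5. The fallback uses known chemistry and sets out from 6. Sensitised photo-oxygenation (O2, methylene blue, hν, CH2Cl2, −40 °C), the known [4+2] addition of singlet oxygen across C5–C8 of a carotenoid end group (modest yield), gives the 5,8-endoperoxide F1. Kornblum–DeLaMare fragmentation (Et3N, CH2Cl2, 0 °C) gives the (Z)-5-hydroxy-6-en-8-one F2. SmI2 (THF/MeOH, −78 °C) then cleaves the vinylogous α-hydroxyl, and kinetic protonation of the dienolate at C7 returns to the route at 10.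

**Step 6.** The ketone enolate may open the oxirane before it is silylated, giving the 5-hydroxy-6-en-8-one, or the amide base may abstract a ring proton at C4 instead of C18. The fallback sets out from 11. Luche reduction (NaBH4, CeCl3, MeOH, −40 °C) removes the enolisable ketone and gives the 8-hydroxy epoxide F3 (C8 epimers). LiNEt2 (5 equiv, THF, 0 °C to rt) isomerises the oxirane on the trialkoxide to the 3,6,8-triol F4. MnO2 (CH2Cl2, rt) oxidises only the polyene-allylic C8 carbinol and returns to the route at 14.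

**Step 7.** C3 is hindered by the syn-axial C1 methyl, so elimination to a diene may compete with substitution. The fallback sets out from 14. Tf2O, pyridine, CH2Cl2, −40 °C gives the 3-triflate F5 (the tertiary 6-hydroxyl reacts much more slowly). Sulfonate displacement with CsO2CCH2Cl and 18-crown-6 in toluene at rt inverts C3 and returns to the route at 15.

## Further compounds

F1 | step 4 | 5,8-endoperoxide (5,8-epidioxy-5,8-dihydro derivative) of 6, C5/C8 left open | CC12C[C@@H](O)CC(C)(C)C1=CC(OO2)/C(C)=C/C=C/C(C)=C/C=C/C=C(C)/C=C/C=C(C)/C=C/[C@H]1C(C)=C[C@H](O[Si](C)(C)C(C)(C)C)CC1(C)C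

F2 | step 4 | (Z)-3,5-dihydroxy-6-en-8-one (γ-hydroxy enone), C5 left open | CC1(O)C[C@@H](O)CC(C)(C)/C1=C/C(=O)/C(C)=C/C=C/C(C)=C/C=C/C=C(C)/C=C/C=C(C)/C=C/[C@H]1C(C)=C[C@H](O[Si](C)(C)C(C)(C)C)CC1(C)C

F3 | step 6 | (3S,5S,6R)-5,6-epoxy-3,8-diol, C8 epimers | C[C@]12C[C@@H](O)CC(C)(C)[C@]1(O2)CC(O)/C(C)=C/C=C/C(C)=C/C=C/C=C(C)/C=C/C=C(C)/C=C/[C@H]1C(C)=C[C@H](O[Si](C)(C)C(C)(C)C)CC1(C)C

F4 | step 6 | (3S,6R)-5(18)-ene-3,6,8-triol, C8 epimers | C=C1C[C@@H](O)CC(C)(C)[C@]1(O)CC(O)/C(C)=C/C=C/C(C)=C/C=C/C=C(C)/C=C/C=C(C)/C=C/[C@H]1C(C)=C[C@H](O[Si](C)(C)C(C)(C)C)CC1(C)C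

F5 | step 7 | (3S)-3-triflate of 14 | C=C1C[C@@H](OS(=O)(=O)C(F)(F)F)CC(C)(C)[C@]1(O)CC(=O)/C(C)=C/C=C/C(C)=C/C=C/C=C(C)/C=C/C=C(C)/C=C/[C@H]1C(C)=C[C@H](O[Si](C)(C)C(C)(C)C)CC1(C)C
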